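**Amounts seen.** By 20.0 min the blue run, the very flask asked about, shows 64.0% of its J as E and Q.

the same everywhere: J 0.050 M; D 11 mM (held)

| flask | remark | time |
|---|---|---|
| blue | the very flask that is asked about, followed so far |  |
| flask |  | 1.0 h |

blue run (percent of the J charged)

| time / min | E / % | Q / % |
|---|---|---|
| 2.50 | 6 | 3 |
| 8.00 | 18 | 12 |
| 15.0 | 30 | 19 |
| 20.0 | 44 | 20 |
| 30.0 | 47 | 27 |

(readings scatter by 2 percentage points)

- concentration of E at 1.0 h, in M
- concentration of Q at 1.0 h, in M
- concentration of J at 1.0 h, in M

- the numbers in the tables scatter with a standard deviation of 2 percentage points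
- at the start none of D is in solution

**Loss constant.** We assume that dissolved D stands near 11 mM through the run, though none is in solution at the start. J then falls pseudo-first-order. The reading above gives 0.0511 /min as the loss constant k, minus the ln of the share E and Q leave, divided by the time. This counts E and Q as the whole loss of J. The last reading of the blue run gives 0.0449 /min, a lower value.

**Our bracket.** As J keeps falling, c_J at 1.0 h stays under the 0.0130 M that the last reading leaves. First-order decay tightens this. With the sum at 20.0 min set two standard deviations low, k becomes 0.0438 /min, and holding k gives 0.00361 M of J as our upper end. Set two high, k becomes 0.0596 /min, and holding k gives 0.00140 M of J as our lower end. We commit to 0.00233 M.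

**The forecast.** It gives c_E = 0.03 M, c_Q = 0.0167 M and c_J = 0.0035 M. Its c_J lies inside our bracket but above our value. It warns that “slowing or catalyst death would leave more J”.

**The flask.** At 1.0 h the flask holds c_J = 0.00191 M, c_E = 0.0295 M and c_Q = 0.0155 M, so its c_J lies inside the bracket and below our value.

    J + X → E (k = 0.0560 /M/s)
    J → Q (k = 2.90 × 10⁻⁴ /s)
    2 J → G (k = 0.00110 /M/s)
    D ⇌ X, rate k4*(csat - [X]) (kL = 0.0200 /s)

**Carried on.** At 0.100 h c_X in the flask stands at 0.00993 M, against a saturation value of 11 mM. For the same flask read at 15 min, k gives 0.0232 M of J, and it holds 0.0223 M.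

The earlier runs and the new flask are simulated with made-up constants; noise was put on by code.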